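**Strategy.** Everything rests on cutting the three O1–C2 bonds of dihydrobenzofuran rings A, B and C in one retrosynthetic stroke. Each C2 bears a 4-oxyphenyl group and lies beside an aryl-substituted C3, so a single Lewis-acid treatment ionises three 4-methoxybenzylic carbinols, closes three five-membered rings and sets three C2 centres trans to C3. The precursor is an (E)-stilbene carrying three 2-aryl-2-(2-hydroxyaryl)-1-(4-methoxyphenyl)ethanol units whose C3 centres (S, R, S) come from rhodium–diene arylation of nitrostyrenes; the carbinols are installed last, by a threefold Nef reaction to lactols and threefold Grignard addition, so no free diarylacetaldehyde is ever handled.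

Key step: step 16

Remarks before the steps
- Numbering: benzofuran numbering for each unit. Unit A has the C7 oxygen and the alkene on C5. Unit B is central, with the alkene on C6. Unit C has the C6 oxygen and is bonded through its C4 to C3 of unit B.
- Structures: the target is all-trans, (2S,3S) in unit A, (2R,3R) in unit B, (2S,3S) in unit C. Precursor 21 and product 22 as drawn below carry C3 = S (A), R (B), S (C), consistent with each other and with the target.
- Design of the precursor: 21 is released in the last operation before the key step, with its three ortho-phenols already free, so no protecting group has to be removed in the presence of the acid-labile carbinols.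
- Assumption: aldehyde 7 is bought (otherwise one step from 2-bromo-4,6-dimethoxybenzaldehyde with BCl3, which cleaves only the methoxy group ortho to the formyl group).
- Assumption: the face of attack in each rhodium step is fixed here. Which antipode of the diene 2,5-diphenylbicyclo[2.2.2]octa-2,5-diene (Ph-bod*) delivers it is to be confirmed on the parent nitrostyrene. The antipode giving Si-face attack is called L-Si, its mirror image L-Re.
- Assumption: 4-methoxyphenylmagnesium bromide (20) is used as the commercial THF solution.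
- Handling: compounds 6 and 16 onward are kept from light and air.

**Route**

Step 1
Reactants: 1 5-bromo-2-hydroxy-3-methoxybenzaldehyde
Product: 2 5-bromo-3-methoxy-2-(methoxymethoxy)benzaldehyde
Conditions: MOMCl, i-Pr2NEt, CH2Cl2, 0 °C to rt
Reagents that add atoms: chloromethyl methyl ether, COCCl
Why: O-alkylation of the phenol (Williamson-type acetal protection) masks the acidic OH, which would otherwise give an unreactive phenoxide-conjugated nitroalkene in the rhodium step.

Step 2
Reactants: 2 5-bromo-3-methoxy-2-(methoxymethoxy)benzaldehyde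
Product: 3 (E)-5-bromo-1-methoxy-2-(methoxymethoxy)-3-(2-nitrovinyl)benzene
Conditions: MeNO2 (solvent), NH4OAc (0.5 equiv), 90 °C
Reagents that add atoms: nitromethane, C[N+](=O)[O-]
Why: Henry (nitroaldol) condensation with dehydration should give the conjugated nitroalkene as the thermodynamic E isomer, the weakly acidic buffer leaving the MOM acetal intact.

Step 3
Reactants: 3 (E)-5-bromo-1-methoxy-2-(methoxymethoxy)-3-(2-nitrovinyl)benzene; 4 3,5-dimethoxyphenylboronic acid
Product: 5 (S)-5-bromo-1-[1-(3,5-dimethoxyphenyl)-2-nitroethyl]-3-methoxy-2-(methoxymethoxy)benzene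
Conditions: [RhCl(C2H4)2]2 (2.5 mol %), Ph-bod* (L-Si, 6 mol %), KHF2 (2 equiv, activator), toluene/H2O 10:1, 60 °C
Reagents that add atoms: none
Why: Hayashi–Miyaura rhodium-catalysed asymmetric conjugate addition, in which the diene-bound aryl-rhodium species delivers the 3,5-dimethoxyphenyl group to the Si face of C-β and so sets C3 of unit A as S, the aryl bromide being inert to monovalent rhodium.

Step 4
Reactants: 5 (S)-5-bromo-1-[1-(3,5-dimethoxyphenyl)-2-nitroethyl]-3-methoxy-2-(methoxymethoxy)benzene
Product: 6 (S)-1-[1-(3,5-dimethoxyphenyl)-2-nitroethyl]-3-methoxy-2-(methoxymethoxy)-5-vinylbenzene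
Conditions: vinylboronic acid pinacol ester, PdCl2(dppf) (3 mol %), K2CO3, dioxane/H2O, 80 °C; work-up at pH 5–6
Reagents that add atoms: 4,4,5,5-tetramethyl-2-vinyl-1,3,2-dioxaborolane, C=CB1OC(C)(C)C(C)(C)O1
Why: Suzuki–Miyaura coupling at the aryl bromide installs the vinyl group; carbonate deprotonates the nitroalkane only reversibly at C2, and the non-acidic C3 centre is untouched.

Step 5
Reactants: 7 2-bromo-6-hydroxy-4-methoxybenzaldehyde
Product: 8 2-bromo-4-methoxy-6-(methoxymethoxy)benzaldehyde
Conditions: MOMCl, i-Pr2NEt, CH2Cl2, 0 °C to rt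
Reagents that add atoms: chloromethyl methyl ether, COCCl
Why: O-alkylation of the phenol (Williamson-type acetal protection), as in step 1.

Step 6
Reactants: 8 2-bromo-4-methoxy-6-(methoxymethoxy)benzaldehyde
Product: 9 (E)-1-bromo-5-methoxy-3-(methoxymethoxy)-2-(2-nitrovinyl)benzene
Conditions: MeNO2 (solvent), NH4OAc (0.5 equiv), 90 °C
Reagents that add atoms: nitromethane, C[N+](=O)[O-]
Why: Henry condensation with dehydration, which is routine for 2,6-disubstituted benzaldehydes and gives the E nitroalkene.

Step 7
Reactants: 9 (E)-1-bromo-5-methoxy-3-(methoxymethoxy)-2-(2-nitrovinyl)benzene; 4 3,5-dimethoxyphenylboronic acid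
Product: 10 (S)-1-bromo-2-[1-(3,5-dimethoxyphenyl)-2-nitroethyl]-5-methoxy-3-(methoxymethoxy)benzene
Conditions: [RhCl(C2H4)2]2 (2.5 mol %), Ph-bod* (L-Si, 6 mol %), KHF2 (2 equiv, activator), toluene/H2O 10:1, 70 °C
Reagents that add atoms: none
Why: Hayashi–Miyaura asymmetric conjugate addition of an unhindered aryl-rhodium species to a strongly activated nitroalkene, which tolerates the two ortho substituents; Si-face delivery sets C3 of unit C as S.

Step 8
Reactants: 10 (S)-1-bromo-2-[1-(3,5-dimethoxyphenyl)-2-nitroethyl]-5-methoxy-3-(methoxymethoxy)benzene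
Product: 11 (S)-2-{2-[1-(3,5-dimethoxyphenyl)-2-nitroethyl]-5-methoxy-3-(methoxymethoxy)phenyl}-4,4,5,5-tetramethyl-1,3,2-dioxaborolane
Conditions: B2pin2, PdCl2(dppf) (5 mol %), KOAc, dioxane, 90 °C
Reagents that add atoms: bis(pinacolato)diboron, CC1(C)OB(OC1(C)C)B1OC(C)(C)C(C)(C)O1
Why: Miyaura borylation, in which zerovalent palladium inserts into the C–Br bond and acetate-assisted transmetalation with B2pin2 gives the boronate; the weak base spares the nitroalkane, and attack of its nitronate on this bromide would need a four-membered ring.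

Step 9
Reactants: 12 4-bromo-2-hydroxybenzaldehyde
Product: 13 4-bromo-2-(methoxymethoxy)benzaldehyde
Conditions: MOMCl, i-Pr2NEt, CH2Cl2, 0 °C to rt
Reagents that add atoms: chloromethyl methyl ether, COCCl
Why: O-alkylation of the phenol (Williamson-type acetal protection), as in step 1.

Step 10
Reactants: 13 4-bromo-2-(methoxymethoxy)benzaldehyde
Product: 14 (E)-4-bromo-2-(methoxymethoxy)-1-(2-nitrovinyl)benzene
Conditions: MeNO2 (solvent), NH4OAc (0.5 equiv), 90 °C
Reagents that add atoms: nitromethane, C[N+](=O)[O-]
Why: Henry condensation with dehydration gives the E nitroalkene.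

Step 11
Reactants: 14 (E)-4-bromo-2-(methoxymethoxy)-1-(2-nitrovinyl)benzene; 11 (S)-aryl pinacol boronate of unit C
Product: 15 4-bromo-1-[(1R)-1-{2-[(1S)-1-(3,5-dimethoxyphenyl)-2-nitroethyl]-5-methoxy-3-(methoxymethoxy)phenyl}-2-nitroethyl]-2-(methoxymethoxy)benzene
Conditions: [RhCl(C2H4)2]2 (5 mol %), Ph-bod* (L-Re, 12 mol %), KHF2 (3 equiv, activator), toluene/H2O 10:1, 80 °C; 14 in excess (1.5 equiv)
Reagents that add atoms: none
Why: Hayashi–Miyaura asymmetric conjugate addition in which KHF2 turns the boronate into the trifluoroborate without generating the nitronate of 11, and the mirror-image diene sends ring C to the Re face of C-β of 14, setting C3 of unit B as R under catalyst control while C3 of unit C is untouched.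

Step 12
Reactants: 15 bis-nitro aryl bromide (units B and C); 6 (S)-styrene of unit A
Product: 16 (E)-stilbene tris(MOM ether) tris(nitroalkane), C3 = S (A), R (B), S (C)
Conditions: Pd(OAc)2 (5 mol %), P(o-tol)3 (12 mol %), Et3N, DMF, 90 °C, dark
Reagents that add atoms: none
Why: Mizoroki–Heck reaction, in which syn-carbopalladation of the styrene by the aryl-palladium species from 15 and syn-β-hydride elimination give the (E)-stilbene; the triarylphosphine/amine system does not arylate nitronates.

Step 13
Reactants: 16 (E)-stilbene tris(MOM ether) tris(nitroalkane)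
Product: 17 (E)-stilbene triphenol tris(nitroalkane)
Conditions: 3 M aq. HCl, MeOH/THF, 45 °C, dark
Reagents that add atoms: none
Why: Acid-catalysed acetal methanolysis removes all three MOM groups at a stage where nothing acid-labile is present, since nitroalkanes and the stilbene tolerate dilute HCl.

Step 14
Reactants: 17 (E)-stilbene triphenol tris(nitroalkane)
Product: 19 (E)-stilbene tris-lactol (three 3-aryl-2,3-dihydrobenzofuran-2-ol units; anomers mixed), via hexasodium nitronate-phenoxide salt 18 (not isolated)
Conditions: NaOMe (7 equiv), MeOH, 0 °C, Ar; then aq. TiCl3 (13 equiv) buffered with NH4OAc to pH 5–6, THF/H2O, 0 °C to rt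
Reagents that add atoms: water, O; sodium methoxide, C[O-].[Na+] (sodium of 18 only)
Why: Nef reaction in its reductive titanium trichloride form, in which trivalent titanium reduces each nitronate to the imine, which hydrolyses and is captured at once by the ortho-phenol as the five-membered hemiacetal, so C3 of units A, B and C never sits beside a free enolisable aldehyde and no strong acid is present to dehydrate the lactols to benzofurans.

Step 15
Reactants: 19 (E)-stilbene tris-lactol; 20 4-methoxyphenylmagnesium bromide (three molecules add to carbon, one at each lactol carbon)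
Product: 21 (E)-stilbene tris(carbinol) triphenol, C3 = S (A), R (B), S (C), carbinol centres mixed
Conditions: 20 (10 equiv, of which six are consumed: three as base, three as nucleophile), THF, −20 to 0 °C; sat. aq. NH4Cl; rapid filtration through Et3N-deactivated silica
Reagents that add atoms: 4-methoxyphenylmagnesium bromide (the two further molecules that supply the second and third 4-methoxyphenyl groups), COc1ccc([Mg]Br)cc1.COc1ccc([Mg]Br)cc1
Why: Grignard addition to lactols, in which at each of the three sites one molecule of 20 deprotonates the lactol and opens it to its magnesium phenoxide aldehyde and a second molecule adds to the carbonyl faster than it can enolise it, so six molecules are consumed and three 4-methoxyphenyl groups are built in; the new carbinol centres form as mixtures, which is harmless because step 16 erases them.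

Step 16
Reactants: 21 (E)-stilbene tris(carbinol) triphenol
Product: 22 nona-O-methyl ether of the target, (2S,3S) in unit A, (2R,3R) in unit B, (2S,3S) in unit C
Conditions: BF3·OEt2 (6 equiv), 4 Å molecular sieves, CH2Cl2 (5 mM), −78 to −30 °C, dark; then Et3N, aq. NaHCO3
Reagents that add atoms: none
Why: BF3 binds each benzylic hydroxyl and expels it, giving a 4-methoxyphenyl-stabilised cation (a para-quinone methide oxocarbenium) that the neighbouring phenol captures; the closest known reaction is the acid-mediated cyclodehydration of 2-(2-hydroxyaryl)-1,2-diarylethanols to trans-2,3-diaryl-2,3-dihydrobenzofurans, here run at three sites in one flask. Ring A, ring B and ring C each close in a 5-exo-trig mode, the phenolic oxygen (O1) adding to the exocyclic cationic carbon C2. C2 of unit A is controlled by C3 of unit A, C2 of unit B by C3 of unit B and C2 of unit C by C3 of unit C: oxygen adds anti to the C3 aryl group and, because ionisation is reversible, any cis ring reopens and settles as the trans isomer, so the mixed carbinol configurations do not matter. The step needs O-capture to win over Friedel–Crafts attack by the 3,5-dimethoxyphenyl rings, loss of the C3 proton and protonation of the stilbene. The ortho-phenol sits five atoms from each cation whereas the nearest electron-rich arene could only close a seven-membered ring, sieves and low temperature keep proton activity down, and the anisyl carbinols ionise far more easily than the stilbene is protonated.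

Step 17
Reactants: 22 nona-O-methyl ether of the target
Product: 23 target CNP0265934.1
Conditions: BBr3 (30 equiv), CH2Cl2, −78 °C to rt, dark; MeOH then H2O at −78 °C; reversed-phase chromatography
Reagents that add atoms: none
Why: Lewis-acid cleavage of aryl methyl ethers, in which BBr3 coordinates each methoxy oxygen, bromide removes the methyl group by SN2 and hydrolysis frees the nine phenols; any transient opening of an O1–C2 bond recloses to the trans ring.

**Compound list**

1 | 5-bromo-2-hydroxy-3-methoxybenzaldehyde | COc1cc(Br)cc(C=O)c1O | starting material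
2 | 5-bromo-3-methoxy-2-(methoxymethoxy)benzaldehyde | COCOc1c(OC)cc(Br)cc1C=O | intermediate
3 | (E)-5-bromo-1-methoxy-2-(methoxymethoxy)-3-(2-nitrovinyl)benzene | COCOc1c(OC)cc(Br)cc1/C=C/[N+](=O)[O-] | intermediate
4 | 3,5-dimethoxyphenylboronic acid | COc1cc(OC)cc(B(O)O)c1 | starting material
5 | (S)-5-bromo-1-[1-(3,5-dimethoxyphenyl)-2-nitroethyl]-3-methoxy-2-(methoxymethoxy)benzene | [O-][N+](=O)C[C@@H](c1cc(OC)cc(OC)c1)c1cc(Br)cc(OC)c1OCOC | intermediate
6 | (S)-1-[1-(3,5-dimethoxyphenyl)-2-nitroethyl]-3-methoxy-2-(methoxymethoxy)-5-vinylbenzene | [O-][N+](=O)C[C@@H](c1cc(OC)cc(OC)c1)c1cc(C=C)cc(OC)c1OCOC | intermediate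
7 | 2-bromo-6-hydroxy-4-methoxybenzaldehyde | O=Cc1c(O)cc(OC)cc1Br | starting material
8 | 2-bromo-4-methoxy-6-(methoxymethoxy)benzaldehyde | O=Cc1c(OCOC)cc(OC)cc1Br | intermediate
9 | (E)-1-bromo-5-methoxy-3-(methoxymethoxy)-2-(2-nitrovinyl)benzene | [O-][N+](=O)/C=C/c1c(OCOC)cc(OC)cc1Br | intermediate
10 | (S)-1-bromo-2-[1-(3,5-dimethoxyphenyl)-2-nitroethyl]-5-methoxy-3-(methoxymethoxy)benzene | Brc1cc(OC)cc(OCOC)c1[C@H](c1cc(OC)cc(OC)c1)C[N+](=O)[O-] | intermediate
11 | (S)-2-{2-[1-(3,5-dimethoxyphenyl)-2-nitroethyl]-5-methoxy-3-(methoxymethoxy)phenyl}-4,4,5,5-tetramethyl-1,3,2-dioxaborolane | CC1(C)OB(OC1(C)C)c1cc(OC)cc(OCOC)c1[C@H](c1cc(OC)cc(OC)c1)C[N+](=O)[O-] | intermediate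
12 | 4-bromo-2-hydroxybenzaldehyde | O=Cc1ccc(Br)cc1O | starting material
13 | 4-bromo-2-(methoxymethoxy)benzaldehyde | O=Cc1ccc(Br)cc1OCOC | intermediate
14 | (E)-4-bromo-2-(methoxymethoxy)-1-(2-nitrovinyl)benzene | [O-][N+](=O)/C=C/c1ccc(Br)cc1OCOC | intermediate
15 | 4-bromo-1-[(1R)-1-{2-[(1S)-1-(3,5-dimethoxyphenyl)-2-nitroethyl]-5-methoxy-3-(methoxymethoxy)phenyl}-2-nitroethyl]-2-(methoxymethoxy)benzene | Brc1ccc([C@H](C[N+](=O)[O-])c2cc(OC)cc(OCOC)c2[C@H](c2cc(OC)cc(OC)c2)C[N+](=O)[O-])c(OCOC)c1 | intermediate
16 | (E)-1-{3-[(1S)-1-(3,5-dimethoxyphenyl)-2-nitroethyl]-5-methoxy-4-(methoxymethoxy)phenyl}-2-{4-[(1R)-1-{2-[(1S)-1-(3,5-dimethoxyphenyl)-2-nitroethyl]-5-methoxy-3-(methoxymethoxy)phenyl}-2-nitroethyl]-3-(methoxymethoxy)phenyl}ethene | [O-][N+](=O)C[C@@H](c1cc(OC)cc(OC)c1)c1cc(/C=C/c2ccc([C@H](C[N+](=O)[O-])c3cc(OC)cc(OCOC)c3[C@H](c3cc(OC)cc(OC)c3)C[N+](=O)[O-])c(OCOC)c2)cc(OC)c1OCOC | intermediate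
17 | triphenol of 16 (the three MOM ethers replaced by OH; C3 = S, R, S) | [O-][N+](=O)C[C@@H](c1cc(OC)cc(OC)c1)c1cc(/C=C/c2ccc([C@H](C[N+](=O)[O-])c3cc(OC)cc(O)c3[C@H](c3cc(OC)cc(OC)c3)C[N+](=O)[O-])c(O)c2)cc(OC)c1O | intermediate
18 | hexasodium salt of 17 (three nitronates, three phenoxides) | [O-][N+]([O-])=C[C@@H](c1cc(OC)cc(OC)c1)c1cc(/C=C/c2ccc([C@H](C=[N+]([O-])[O-])c3cc(OC)cc([O-])c3[C@H](c3cc(OC)cc(OC)c3)C=[N+]([O-])[O-])c([O-])c2)cc(OC)c1[O-].[Na+].[Na+].[Na+].[Na+].[Na+].[Na+] | intermediate (not isolated)
19 | tris-lactol: (E)-alkene joining C5 of (3S)-3-(3,5-dimethoxyphenyl)-7-methoxy-2,3-dihydrobenzofuran-2-ol (unit A) to C6 of a (3R)-2,3-dihydrobenzofuran-2-ol (unit B) whose C3 is bonded to C4 of (3S)-3-(3,5-dimethoxyphenyl)-6-methoxy-2,3-dihydrobenzofuran-2-ol (unit C); anomeric centres mixed | OC1Oc2c(OC)cc(/C=C/c3ccc4c(c3)OC(O)[C@@H]4c3cc(OC)cc4c3[C@H](c3cc(OC)cc(OC)c3)C(O)O4)cc2[C@@H]1c1cc(OC)cc(OC)c1 | intermediate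
20 | 4-methoxyphenylmagnesium bromide | COc1ccc([Mg]Br)cc1 | starting material
21 | (E)-1-{3-[(1S)-1-(3,5-dimethoxyphenyl)-2-hydroxy-2-(4-methoxyphenyl)ethyl]-4-hydroxy-5-methoxyphenyl}-2-{4-[(1R)-1-{2-[(1S)-1-(3,5-dimethoxyphenyl)-2-hydroxy-2-(4-methoxyphenyl)ethyl]-3-hydroxy-5-methoxyphenyl}-2-hydroxy-2-(4-methoxyphenyl)ethyl]-3-hydroxyphenyl}ethene, carbinol centres mixed | COc1ccc(C(O)[C@@H](c2cc(OC)cc(OC)c2)c2cc(/C=C/c3ccc([C@H](C(O)c4ccc(OC)cc4)c4cc(OC)cc(O)c4[C@H](c4cc(OC)cc(OC)c4)C(O)c4ccc(OC)cc4)c(O)c3)cc(OC)c2O)cc1 | intermediate (key-step precursor)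
22 | nona-O-methyl ether: (E)-alkene joining C5 of (2S,3S)-3-(3,5-dimethoxyphenyl)-7-methoxy-2-(4-methoxyphenyl)-2,3-dihydrobenzofuran (unit A) to C6 of a (2R,3R)-2-(4-methoxyphenyl)-2,3-dihydrobenzofuran (unit B) whose C3 is bonded to C4 of (2S,3S)-3-(3,5-dimethoxyphenyl)-6-methoxy-2-(4-methoxyphenyl)-2,3-dihydrobenzofuran (unit C) | COc1ccc([C@H]2Oc3c(OC)cc(/C=C/c4ccc5c(c4)O[C@@H](c4ccc(OC)cc4)[C@@H]5c4cc(OC)cc5c4[C@H](c4cc(OC)cc(OC)c4)[C@@H](c4ccc(OC)cc4)O5)cc3[C@@H]2c2cc(OC)cc(OC)c2)cc1 | intermediate (key-step product)
23 | CNP0265934.1: 22 with all nine methoxy groups as hydroxyl, (2S,3S) unit A, (2R,3R) unit B, (2S,3S) unit C, E alkene | Oc1ccc([C@H]2Oc3c(O)cc(/C=C/c4ccc5c(c4)O[C@@H](c4ccc(O)cc4)[C@@H]5c4cc(O)cc5c4[C@H](c4cc(O)cc(O)c4)[C@@H](c4ccc(O)cc4)O5)cc3[C@@H]2c2cc(O)cc(O)c2)cc1 | target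

**Step count.** Total: 17 steps. Longest linear sequence: 11 steps (5, 6, 7, 8, 11, 12, 13, 14, 15, 16, 17).

**Steps most likely to fail**

Step 11. Boron-to-rhodium transfer from the ortho-branched boronate may be slower than protodeboronation and nitroalkene oligomerisation, and the diene antipode may be mismatched with the existing C3 centre of unit C, so conversion or facial control may be poor. Fallback, from 11 and 14 back to 15: catalyst control is given up at this one centre. A base-free conjugate addition with a cationic divalent-palladium catalyst (Pd(O2CCF3)2, 2,2'-bipyridine, MeOH/H2O, 50 °C) is a known aryl-boron addition to nitroalkenes that needs no hydroxo-metal species and leaves aryl bromides alone. It should give 15 together with its epimer at C3 of unit B, the (1S,1'S) bis-nitro bromide F1. Because C3 of unit C is already fixed, the two are diastereomers and are separated by chromatography; 15 re-enters at step 12.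

Step 14. The reduction may stall at the aldoxime, the transient imine may tautomerise to a diaryl enamine and erode C3, or a lactol may lose water to a benzofuran. Fallback, from 17 back to 19: the Nef reaction is split into two stages with different reagents. SnCl2·2H2O, PhSH and Et3N in MeCN reduce the three nitro groups only as far as the oxime, giving the tris(aldoxime) triphenol F2. Oxime exchange with aqueous glyoxylic acid (THF/H2O, rt) then frees the aldehydes under non-reducing, weakly acidic conditions, and they close to the tris-lactol 19.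

Step 16. Irreversible Friedel–Crafts capture of a C2 cation (seven-membered ring between C2 of unit B and the 3,5-dimethoxyphenyl ring on C3 of unit C), loss of a C3 proton to a triarylethylene, or incomplete drift of cis rings to trans may lower yield or stereochemical purity. Fallback, from 21 back to 22: the three O1–C2 bonds are formed without free cations by threefold intramolecular Mitsunobu etherification (PPh3, DIAD, THF, 0 °C). This closes each ring with inversion at its carbinol and so gives the nona-O-methyl ether as a mixture of C2 epimers F3. The cis rings are then equilibrated to trans in a separate, dilute, catalytic acid treatment (TsOH, CH2Cl2, 0 °C), which only reopens and recloses existing O1–C2 bonds, to give 22.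

Further compounds
F1 | step 11 | 4-bromo-1-[(1S)-1-{2-[(1S)-1-(3,5-dimethoxyphenyl)-2-nitroethyl]-5-methoxy-3-(methoxymethoxy)phenyl}-2-nitroethyl]-2-(methoxymethoxy)benzene (epimer of 15 at C3 of unit B) | Brc1ccc([C@@H](C[N+](=O)[O-])c2cc(OC)cc(OCOC)c2[C@H](c2cc(OC)cc(OC)c2)C[N+](=O)[O-])c(OCOC)c1
F2 | step 14 | tris(aldoxime) triphenol: 17 with each CH2NO2 group replaced by CH=NOH, oxime geometry mixed | ON=C[C@@H](c1cc(OC)cc(OC)c1)c1cc(/C=C/c2ccc([C@H](C=NO)c3cc(OC)cc(O)c3[C@H](c3cc(OC)cc(OC)c3)C=NO)c(O)c2)cc(OC)c1O
F3 | step 16 | nona-O-methyl ether as a mixture of C2 epimers (C3 centres as in 22) | COc1ccc(C2Oc3c(OC)cc(/C=C/c4ccc5c(c4)OC(c4ccc(OC)cc4)[C@@H]5c4cc(OC)cc5c4[C@H](c4cc(OC)cc(OC)c4)C(c4ccc(OC)cc4)O5)cc3[C@@H]2c2cc(OC)cc(OC)c2)cc1
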